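**Retrosynthetic overview**
1. The 3'-OH is unmasked last from a benzyl ether; nothing else in the molecule carries a protecting group.
2. Ring C is the only ring formed. Its C4 carbonyl carbon has just two carbon neighbours, C4a of ring A and C3, so it is cut at C4a–C4, C4–C3 and O1–C2 into an A-ring aryl iodide, carbon monoxide (C4) and a B-ring arylacetylene (C3≡C2).
3. C4a lies on the mirror axis of ring A (its ortho carbons C5 and C8a both carry oxygen, C7–OMe is para). A symmetric 2-iodo-5-methoxyresorcinol therefore needs no protection: whichever hydroxyl closes becomes O1, the other is the 5-OH.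
4. A-ring piece: iodination of 5-methoxyresorcinol between the hydroxyls. B-ring alkyne: from 2,6-dimethoxyphenol by O-benzylation, formylation, bromination, copper-mediated methoxylation and one-carbon homologation of the aldehyde.

Key step: step 7

Remark: the target has no stereocentre and no stereogenic axis or double bond, so the demand for a single enantiomer places no requirement on the route.

**Route**

Step 1
Reactants: 1 2,6-dimethoxyphenol
Product: 2 2-(benzyloxy)-1,3-dimethoxybenzene
Conditions: BnBr, K2CO3, DMF, 60 °C
Reagents that add atoms: benzyl bromide, BrCc1ccccc1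
Why: Williamson ether synthesis, in which the phenoxide of 1 is alkylated by the reactive primary benzylic bromide despite its two flanking methoxy groups.

Step 2
Reactants: 2 2-(benzyloxy)-1,3-dimethoxybenzene
Product: 4 3-(benzyloxy)-2,4-dimethoxybenzaldehyde, via iminium chloride 3 (not isolated)
Conditions: POCl3, DMF, 0 → 75 °C; then ice-water, rt
Reagents that add atoms: N,N-dimethylformamide, CN(C)C=O (formyl carbon); water, O (carbonyl oxygen)
Why: Vilsmeier–Haack formylation, in which the chloroiminium electrophile should attack C4 of 2 (para to one methoxy and ortho to the other, and identical to C6 by symmetry) rather than C5, which is activated only by the out-of-plane central benzyloxy group, as in the formylation of 1,2,3-trimethoxybenzene, and the iminium salt 3 is hydrolysed on aqueous quench.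

Step 3
Reactants: 4 3-(benzyloxy)-2,4-dimethoxybenzaldehyde
Product: 5 3-(benzyloxy)-5-bromo-2,4-dimethoxybenzaldehyde
Conditions: NBS, DMF, 0 °C → rt, dark
Reagents that add atoms: N-bromosuccinimide, O=C1CCC(=O)N1Br
Why: Electrophilic aromatic bromination, which should occur only at C5 because it is para to the 2-OMe, ortho to the 4-OMe and meta to the formyl group, whereas C6 is ortho to the formyl group and activated only by the twisted 3-benzyloxy group.

Step 4
Reactants: 5 3-(benzyloxy)-5-bromo-2,4-dimethoxybenzaldehyde
Product: 6 3-(benzyloxy)-2,4,5-trimethoxybenzaldehyde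
Conditions: NaOMe, CuBr (15 mol %), MeOH–DMF, 100 °C
Reagents that add atoms: sodium methoxide, [Na+].[O-]C
Why: Copper-catalysed Ullmann-type methoxylation of an aryl bromide, in which copper(I) methoxide replaces bromide at C5 while the aldehyde is reversibly masked as its hemiacetal alkoxide in the methoxide medium, as in the classical conversion of bromobenzaldehydes into methoxybenzaldehydes.

Step 5
Reactants: 6 3-(benzyloxy)-2,4,5-trimethoxybenzaldehyde
Product: 7 3-(benzyloxy)-1-ethynyl-2,4,5-trimethoxybenzene
Conditions: dimethyl (1-diazo-2-oxopropyl)phosphonate, K2CO3, MeOH, 0 °C → rt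
Reagents that add atoms: dimethyl (1-diazo-2-oxopropyl)phosphonate (Ohira–Bestmann reagent), CC(=O)C(=[N+]=[N-])P(=O)(OC)OC
Why: Seyferth–Gilbert homologation in the Ohira–Bestmann modification, in which the diazomethylphosphonate anion released by methanolysis adds to the aldehyde, loses dimethyl phosphate and nitrogen, and the alkylidene carbene rearranges by 1,2-hydrogen shift to the terminal alkyne under carbonate conditions that leave the ethers untouched.

Step 6
Reactants: 8 5-methoxyresorcinol
Product: 9 2-iodo-5-methoxybenzene-1,3-diol
Conditions: I2 (1.0 equiv), NaHCO3, H2O–THF, 0 °C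
Reagents that add atoms: iodine, II
Why: Electrophilic aromatic iodination of a phenoxide, which under aqueous bicarbonate should take place at the carbon flanked by both hydroxyls, as in the conversion of resorcinol into 2-iodoresorcinol, with the isomer iodinated next to the methoxy group as the expected minor product to be separated.

Step 7
Reactants: 9 2-iodo-5-methoxybenzene-1,3-diol; 10 carbon monoxide; 7 3-(benzyloxy)-1-ethynyl-2,4,5-trimethoxybenzene
Product: 13 3'-benzyloxy-5-hydroxy-7,2',4',5'-tetramethoxyflavone, via ynone 11 (not isolated), via enaminone 12 (not isolated)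
Conditions: PdCl2(dppf) (5 mol %), CO (20 bar), Et2NH (solvent), 100 °C, no copper
Reagents that add atoms: none
Why: Pd(0) inserts into the C–I bond of 9 (the future C4a), CO inserts to give the aroyl–palladium, and amine-assisted transfer of the acetylide of 7 followed by reductive elimination forms C4a–C4 and C4–C3 in ynone 11. Diethylamine then adds reversibly to the ynone β-carbon to give enaminone 12, and an ortho hydroxyl displaces the amine at that carbon by addition–elimination, forming O1–C2 and the pyranone ring. The closest known reaction type is the palladium-catalysed carbonylative Sonogashira coupling of 2-iodophenols with terminal arylacetylenes in a secondary amine, which gives flavones in one pot. The single ring closure is formally 6-endo-dig on the ynone (6-endo-trig addition–elimination on 12), and no stereocentre is created. The step needs CO insertion to precede alkynylation (otherwise a 2-alkynylphenol and then a benzofuran would form) and 6-endo rather than 5-exo closure (aurone): CO pressure, the absence of copper and the electron-rich aryl–palladium favour insertion, and the Michael polarisation of the ynone and enaminone sends the oxygen to C2, whereas the aurone would need metal-activated anti-Michael attack at C3. Because the iodide sits on the symmetry axis of 9, either hydroxyl gives the same product and the one left over becomes the hydrogen-bonded 5-OH, so ring A needs no protecting group.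

Step 8
Reactants: 13 3'-benzyloxy-5-hydroxy-7,2',4',5'-tetramethoxyflavone
Product: 14 5,3'-dihydroxy-7,2',4',5'-tetramethoxyflavone
Conditions: H2 (1 atm), 10% Pd/C, EtOAc–MeOH, rt
Reagents that add atoms: none
Why: Catalytic hydrogenolysis of a benzyl aryl ether on Pd/C, which should cleave only the O–CH2Ph bond at 1 atm and room temperature while the methyl ethers, the chelated 5-OH and the doubly aryl-conjugated C2=C3 bond of the flavone are retained.

**Compound list**
1 | 2,6-dimethoxyphenol | COc1cccc(OC)c1O | starting material
2 | 2-(benzyloxy)-1,3-dimethoxybenzene | COc1cccc(OC)c1OCc1ccccc1 | intermediate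
3 | N-{[3-(benzyloxy)-2,4-dimethoxyphenyl]methylidene}-N-methylmethanaminium chloride (iminium chloride formed in the flask in step 2) | C[N+](C)=Cc1ccc(OC)c(OCc2ccccc2)c1OC.[Cl-] | intermediate
4 | 3-(benzyloxy)-2,4-dimethoxybenzaldehyde | O=Cc1ccc(OC)c(OCc2ccccc2)c1OC | intermediate
5 | 3-(benzyloxy)-5-bromo-2,4-dimethoxybenzaldehyde | O=Cc1cc(Br)c(OC)c(OCc2ccccc2)c1OC | intermediate
6 | 3-(benzyloxy)-2,4,5-trimethoxybenzaldehyde | O=Cc1cc(OC)c(OC)c(OCc2ccccc2)c1OC | intermediate
7 | 3-(benzyloxy)-1-ethynyl-2,4,5-trimethoxybenzene | C#Cc1cc(OC)c(OC)c(OCc2ccccc2)c1OC | intermediate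
8 | 5-methoxyresorcinol (5-methoxybenzene-1,3-diol) | COc1cc(O)cc(O)c1 | starting material
9 | 2-iodo-5-methoxybenzene-1,3-diol | COc1cc(O)c(I)c(O)c1 | intermediate
10 | carbon monoxide | [C-]#[O+] | starting material
11 | 3-[3-(benzyloxy)-2,4,5-trimethoxyphenyl]-1-(2,6-dihydroxy-4-methoxyphenyl)prop-2-yn-1-one (ynone formed in the flask in step 7) | COc1cc(O)c(C(=O)C#Cc2cc(OC)c(OC)c(OCc3ccccc3)c2OC)c(O)c1 | intermediate
12 | (E)-3-[3-(benzyloxy)-2,4,5-trimethoxyphenyl]-3-(diethylamino)-1-(2,6-dihydroxy-4-methoxyphenyl)prop-2-en-1-one (enaminone formed in the flask in step 7; drawn as the E isomer, the geometry is immaterial for ring closure) | CCN(CC)/C(=C/C(=O)c1c(O)cc(OC)cc1O)c1cc(OC)c(OC)c(OCc2ccccc2)c1OC | intermediate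
13 | 3'-benzyloxy-5-hydroxy-7,2',4',5'-tetramethoxyflavone | COc1cc(O)c2c(=O)cc(-c3cc(OC)c(OC)c(OCc4ccccc4)c3OC)oc2c1 | intermediate
14 | 5,3'-dihydroxy-7,2',4',5'-tetramethoxyflavone (achiral) | COc1cc(O)c2c(=O)cc(-c3cc(OC)c(OC)c(O)c3OC)oc2c1 | target

**Step count**
Total steps: 8. Longest linear sequence: 7 steps (steps 1–5, 7, 8); step 6 is a one-step side branch.

**Steps most likely to fail**

Step 7 (key step). The aryl–palladium may be alkynylated before CO inserts and then close 5-endo to a benzofuran. The aroyl–palladium may also be captured by diethylamine or a phenoxide, the iodide may be reduced off, or the ynone may close 5-exo. Fallback: the pyranone is built by chalcone oxidation instead, setting out from aldehyde 6 and returning at 13. Claisen–Schmidt condensation of 6 with commercial 1-(2,6-dihydroxy-4-methoxyphenyl)ethanone (CC(=O)c1c(O)cc(OC)cc1O; KOH, EtOH, rt) should give (E)-3-[3-(benzyloxy)-2,4,5-trimethoxyphenyl]-1-(2,6-dihydroxy-4-methoxyphenyl)prop-2-en-1-one F1. Iodine-catalysed oxidative cyclisation in DMSO (cat. I2, 130 °C) should convert it into 13, and step 8 follows unchanged.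

Step 6. Iodination may occur at the carbon between OH and OMe, a second iodine may be introduced, or the electron-rich iodide may lose iodine on acidic handling. Fallback: the iodine is placed by directed metalation, setting out from 8 and returning at 9. Bis-MOM protection (MOMCl, i-Pr2NEt, CH2Cl2) should give 1-methoxy-3,5-bis(methoxymethoxy)benzene F2. Lithiation between the two MOM ethers (n-BuLi, THF, 0 °C) gives [4-methoxy-2,6-bis(methoxymethoxy)phenyl]lithium F3, and iodine quench gives 2-iodo-5-methoxy-1,3-bis(methoxymethoxy)benzene F4. Mild acid methanolysis (cat. HCl, MeOH, 40 °C) releases 9.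

Step 4. The C–Br bond may be reduced instead of substituted, and the unprotected aldehyde may disproportionate in hot methoxide. Fallback: the formyl group becomes the 5'-methoxy group and the bromide becomes the alkyne, setting out from 5 and returning at 7, so that steps 4 and 5 are bypassed. Baeyer–Villiger oxidation (mCPBA, CH2Cl2) should give 3-(benzyloxy)-5-bromo-2,4-dimethoxyphenyl formate F5, and methanolysis (K2CO3, MeOH) gives 3-(benzyloxy)-5-bromo-2,4-dimethoxyphenol F6. O-Methylation (MeI, K2CO3, acetone) gives 3-(benzyloxy)-1-bromo-2,4,5-trimethoxybenzene F7. Copper-free Sonogashira coupling with trimethylsilylacetylene (PdCl2(MeCN)2, XPhos, Cs2CO3, MeCN, 80 °C) gives {[3-(benzyloxy)-2,4,5-trimethoxyphenyl]ethynyl}trimethylsilane F8, and desilylation (K2CO3, MeOH) gives 7.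

**Further compounds**
F1 | step 7 | (E)-3-[3-(benzyloxy)-2,4,5-trimethoxyphenyl]-1-(2,6-dihydroxy-4-methoxyphenyl)prop-2-en-1-one | COc1cc(O)c(C(=O)/C=C/c2cc(OC)c(OC)c(OCc3ccccc3)c2OC)c(O)c1
F2 | step 6 | 1-methoxy-3,5-bis(methoxymethoxy)benzene | COCOc1cc(OC)cc(OCOC)c1
F3 | step 6 | [4-methoxy-2,6-bis(methoxymethoxy)phenyl]lithium | [Li]c1c(OCOC)cc(OC)cc1OCOC
F4 | step 6 | 2-iodo-5-methoxy-1,3-bis(methoxymethoxy)benzene | COCOc1cc(OC)cc(OCOC)c1I
F5 | step 4 | 3-(benzyloxy)-5-bromo-2,4-dimethoxyphenyl formate | O=COc1cc(Br)c(OC)c(OCc2ccccc2)c1OC
F6 | step 4 | 3-(benzyloxy)-5-bromo-2,4-dimethoxyphenol | Oc1cc(Br)c(OC)c(OCc2ccccc2)c1OC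
F7 | step 4 | 3-(benzyloxy)-1-bromo-2,4,5-trimethoxybenzene | COc1cc(Br)c(OC)c(OCc2ccccc2)c1OC
F8 | step 4 | {[3-(benzyloxy)-2,4,5-trimethoxyphenyl]ethynyl}trimethylsilane | C[Si](C)(C)C#Cc1cc(OC)c(OC)c(OCc2ccccc2)c1OC
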